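Two waits compete in these flasks: the wait of a molecule of starting material for its opening, and the wait of the opened molecule for a second intermediate.

| setting | Sunday's | Monday's |
|---|---|---|
| starting material | 0.40 M | 0.40 M |
| partner | 0.400 M | 0.400 M |
| capture agent | 0.0400 M | 0.0400 M |
| temperature | 100 °C | 120 °C |
| time | 3.0 h | 3.0 h |

    starting material → open intermediate (k1 = 0.0079 /min, Ea1 = 106 kJ/mol)
    partner → second intermediate (k2 = 0.022 /min, Ea2 = 106 kJ/mol)
    open intermediate + second intermediate ⇌ target (K3 = 42 /M, k3 = 0.028 /M/min, Ea3 = 73.0 kJ/mol, ΔH3 = −33.0 kJ/mol)
    second intermediate + capture agent → trapped intermediate (k4 = 0.066 /M/min, Ea4 = 88.0 kJ/mol)
    starting material + target → side product (k5 = 0.044 /M/min, Ea5 = 71.0 kJ/mol)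
    (constants at 100 °C)

- percentages count the starting material that a species holds: one side product counts as two
- all constants are for 100 °C and move with temperature by the activation energies and enthalpies

- which of these there is most of at the end, counted by the starting material in it, Sunday's (open intermediate / target / side product / starting material)
- which of these there is most of at the end, counted by the starting material in it, Monday's (open intermediate / target / side product / starting material)
- final amount of the leader among these, as a percentage of the starting material charged, in Sunday's
- final amount of the leader among these, as a percentage of the starting material charged, in Monday's

I follow one molecule. It opens after a mean wait of one over the opening constant, and the rest of the run is its time to couple. I treat coupling as pseudo-first-order, with the partner's charge standing in for the second intermediate. With the constants moved to each temperature: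

Sunday's: mean wait 127 min, N = 0.028 /M/min × 0.400 M × (180 min − 127 min) = 0.598

Monday's: mean wait 22.3 min, coupling constant 0.0927 /M/min, N = 5.85

This coupling count is the expected number of couplings an opened molecule gets, so it has coupled with chance one minus exp(−N). The chance is even at N = 0.693, where, in this count, open intermediate and coupled material draw level.

Sunday's count is lower than that, which gives a chance of 45.0%. Of the 75.9% I reckon opened, 41.7% stays open, so I commit to open intermediate as Sunday's leader.

Monday's count is higher, with a chance of 99.7%, so I commit to target. But N knows no way back. Monday's equilibrium constant is 24.4 /M, and for equal charges of opened molecule and second intermediate the balance stands at 72.7% coupled. So on Monday's N gives me the leader, and I leave the amount open.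

The forecast says open intermediate at 36% for Sunday's, and target at 52% for Monday's, where “the strongly activated first steps finish early”.

The simulation gives Sunday's open intermediate at 36.2%, with target at 24.3%, and Monday's target at 53.7%, with open intermediate at 24.3%. My Sunday's amount was too high.

Counting target and half of side product as coupled, Sunday's has coupled 49.5% of what opened, against my 45.0%. Monday's has coupled 72.7%, against 99.7%. In Monday's the coupling's relaxation half-life at the end, both ways together, is 0.520 h, shorter than the run of 3.0 h, and the final quotient of target over open intermediate and second intermediate comes to 21.8 /M, against the constant's 24.4 /M.

In the repeat of Monday's at 95 °C, the mean wait is 201 min, longer than the run. N comes to −0.173, which counts here as a sign, below 0.693, so I read open intermediate ahead of target. That flask ends with open intermediate at 36.1% and target at 15.0%.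

The constants stand for no real mixture; the rest is arithmetic.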